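## Structural features

The target is an isoflavone. A benzo ring (ring A) is fused through the C4a–C8a bond to a 4-pyranone (ring C), and a 3,4,5-trimethoxyphenyl group (ring B) is attached to C3 through the C3–C1' bond. The molecule has no stereocentre, so no relative or absolute configuration has to be set. Ring A carries two neighbouring oxygens, a methoxy group on C6 and a free hydroxyl on C7; C5, C8 and C2 are unsubstituted CH positions.

The fragile parts are the pyranone, which hydroxide, alkoxides and amines attack at C2 and open, the reducible C2=C3 bond, and the four aryl methyl ethers. The central 4'-methoxy group of ring B is the ether most easily lost to Lewis acids. The ring system itself is not hard to make. The difficulty lies in joining ring C to ring A without relying on the nucleophilicity of ring A, and in telling O6 from O7.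

The key step uses the fact that O1 and C4 are bonded to the adjacent ring A carbons C8a and C4a, the two carbons of an aryne. The remaining unit O1–C2=C3–C4, with ring B on C3, is an enolised 2-aryl-2-formylacetate, that is a 3-hydroxy-2-arylacrylate. When O6 and O7 are tied through one methylene carbon the aryne is symmetric. The two oxygens can be distinguished later because only the 7-hydroxyl, para to C4a, is conjugated with the C4 carbonyl.

## Logic of the disconnections

**15 to 14.** The O7–CH2Ph bond is introduced in the retrosynthetic sense: the free 7-hydroxyl is traced back to a benzyl ether. The phenol has to be masked while O6 is methylated, and a benzyl group leaves under neutral conditions. This removes the only acidic function from the late intermediates. The forward step must stop before the C2=C3 bond is reduced.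

**14 to 13.** The O6–CH3 bond is cut. With O7 blocked, methylation has no selectivity problem. The unsymmetrical ring A pattern is reduced to a monoprotected catechol. The forward step needs a base that alkylates a phenol without opening the pyranone at C2.

**13 to 12.** The O7–CH2Ph bond is cut. In 12 the hydroxyl on C7 is a vinylogous acid and that on C6 is an ordinary phenol, so acidity distinguishes them. Both ring A oxygens become free and equivalent in origin. The forward step must ionise only one hydroxyl.

**12 to 11.** The two hydroxyls are joined through one methylene carbon (two O–CH2 bonds). The bridge makes ring A symmetric with respect to the C4a–C8a bond, which the next cut requires. The forward cleavage of this acetal must spare the three methyl ethers of ring B and the pyranone.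

**11 to 8 and 3, through 9 and 10.** The cuts are O1–C8a and C4–C4a, the two bonds between ring C and ring A. They end on adjacent ring carbons, so ring A becomes the aryne 9 (released from 8), and the rest is 3, which already carries ring B. The bicycle falls into two pieces of similar size, and ring A needs no activating or directing group. The forward step requires attack of the enolate of 3 on 9 through oxygen, an ester cis to the new ether in 10, and acyl substitution faster than protonation of 10. The symmetry of 9 removes any regiochemical question.

**3 to 1 and 2.** The bond between the ester α-carbon and the formyl carbon is cut (C3–C2 in chromone numbering). This is a crossed Claisen retron between an enolisable ester and a formate that cannot enolise. Ring B, C3 and C4 are bought in one piece. The forward step needs the product to be removed from the equilibrium as its enolate.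

**8 to 5, through 6 and 7.** The C–Si bond and the O–S bond of the triflate are cut. An ortho-silyl aryl triflate releases an aryne with fluoride under conditions an ester survives. The silyl group is delivered from oxygen to the carbon that carried bromine, so the ortho relationship is built in. Halogen–metal exchange must be faster than deprotonation of the acetal CH2.

**5 to 4.** The C6–Br bond is cut. C6 is the most nucleophilic and least hindered position of 4. The forward step must monobrominate a very electron-rich, easily oxidised phenol.

## Other disconnections considered

**Alternative 1:** The cut removes three ring A bonds (C5–C6, C4a–C8a and C8–C8a), so ring A is assembled from acyclic pieces. The forward key step is a Dötz benzannulation. The Fischer carbene complex (CO)5Cr=C(OMe)C(OtBu)=CH2 A1, a complex of zerovalent chromium, would combine with the racemic terminal alkyne 3-(tert-butyldimethylsilyloxy)-4-(3,4,5-trimethoxyphenyl)but-1-yne A2 and one carbonyl ligand. The product would be racemic 5-tert-butoxy-2-[1-(tert-butyldimethylsilyloxy)-2-(3,4,5-trimethoxyphenyl)ethyl]-4-methoxyphenol A3.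

- **In favour:** the carbene carbon becomes C6 with its methoxy group, the alkoxyvinyl carbon becomes C7 with a removable tert-butyl ether, and the larger alkyne substituent ends up ortho to the new phenol. O6 and O7 are therefore differentiated from the outset. On this point Alternative 1 is better than the chosen plan. Its key step is also an established reaction type, which is again better.
- **Against:** it builds the one ring that can be bought cheaply. It uses stoichiometric chromium and an air-sensitive carbene complex. A 4-methoxyphenol such as A3 is prone to oxidation to the quinone during removal of the metal. Ring C is not formed: A3 must still be desilylated, oxidised to the deoxybenzoin 1-(4-tert-butoxy-2-hydroxy-5-methoxyphenyl)-2-(3,4,5-trimethoxyphenyl)ethanone A4, extended by one carbon with ring closure, and freed of the tert-butyl group. The stereocentre of A2 and A3 is made only to be destroyed.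
- **Comparison:** structurally it addresses the easier ring. Mechanistically it is on firm ground where step 4 is not. In step economy it is clearly longer, about eleven steps against eight.

**Alternative 2:** The cut is the C3–C1' bond together with O1–C2. The forward key step is a constant-current anodic oxidation of 2,6-dimethoxyphenol A6 in the presence of (E)-1-(4-benzyloxy-2-hydroxy-5-methoxyphenyl)-3-(dimethylamino)prop-2-en-1-one A5. The nucleophilic α-carbon of the enaminone should attack the para position of the oxidised phenol. The ring A hydroxyl then adds to the β-carbon and the amino group leaves. The product would be 7-benzyloxy-3-(4-hydroxy-3,5-dimethoxyphenyl)-6-methoxychromen-4-one A7.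

- **In favour:** no metal and no prefunctionalised ring B are needed, and the ortho positions of A6 are blocked, so only para coupling is possible. The ring A pattern is fixed in A5. After the key step only methylation of the 4'-hydroxyl (which would give 14) and hydrogenolysis remain, two steps against four. On this point it is better than the chosen plan.
- **Against:** A5 contains an electron-rich phenol ring and an enaminone, both oxidisable near the potential of A6. Homo-coupling of A6 competes. A7 is a more electron-rich phenol than A6 and could be oxidised further. The O6/O7 differentiation is not avoided but moved into the synthesis of A5, so on that point the two plans are equal.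
- **Comparison:** structurally it forms the bond to ring B and closes ring C at O1–C2, whereas the chosen plan forms both bonds to ring A. Mechanistically it relies on control of oxidation potentials, the chosen plan on polar addition to an aryne. Oxidative annulations of o-hydroxyaryl enaminones and anodic phenol cross-couplings are known families, so its precedent is somewhat closer than that of step 4. Step economy is about equal.

**Alternative 3:** The cut is C4–C4a alone; O1–C8a is bought with a phenol. The forward key step starts from (Z)-3-[3-(benzyloxy)-4-methoxyphenoxy]-2-(3,4,5-trimethoxyphenyl)acrylic acid A8. Its acid chloride, activated by SnCl4, would acylate the ring A carbon para to the benzyloxy group. The product would be 7-benzyloxy-6-methoxy-3-(3,4,5-trimethoxyphenyl)chromen-4-one A9, which is the same compound as 14. A8 would come from a sulfonate of 3 and 3-(benzyloxy)-4-methoxyphenol A10 by addition–elimination and ester hydrolysis.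

- **In favour:** intramolecular Friedel–Crafts acylation is a classical reaction type, so it is better on precedent. The ring A oxygens are differentiated in A10, so a single hydrogenolysis follows the key step instead of four steps, which is also better. It shares 3 with the chosen plan.
- **Against:** it depends on ring A being activated at the right carbon. Here it is, since the other ortho position lies between two oxygens, but the method is not general. SnCl4 and the HCl formed act on a benzyl ether and four methyl ethers. The acid chloride of a push-pull alkene can lose its geometry. The electron-rich ring B can compete intermolecularly.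
- **Comparison:** structurally it makes one ring C bond in the key step, the chosen plan two. Mechanistically it is an electrophilic substitution governed by ring A electronics, whereas the aryne route is independent of them and needs no Lewis acid. In step economy it is equal or slightly shorter, about seven steps. For this target it would be the more conservative plan. The chosen plan offers the two-bond, convergent ring closure at the price of an untested key step.

Key step: step 4

Remark: 3 is drawn as the hydrogen-bonded Z enol (hydroxyl and ester on the same side). In solution it equilibrates with the E enol and the aldehyde tautomer, and all forms give the same enolate under the basic conditions of step 4.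

## Route

Step 1
Reactants: 1 methyl 2-(3,4,5-trimethoxyphenyl)acetate; 2 methyl formate
Product: 3 methyl (Z)-3-hydroxy-2-(3,4,5-trimethoxyphenyl)prop-2-enoate
Conditions: NaH (2.0 equiv), 2 (4 equiv), THF, 0 °C to rt; then 1 M HCl to pH 3
Reagents that add atoms: none
Why: Crossed Claisen condensation (C-formylation): the ester enolate of 1 adds to the formate 2, which cannot enolise, and the product is drawn out of the equilibrium as its stabilised sodium enolate; acidification should give the enol, held in the Z form by an O–H···O=C hydrogen bond.

Step 2
Reactants: 4 sesamol (1,3-benzodioxol-5-ol)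
Product: 5 6-bromo-1,3-benzodioxol-5-ol
Conditions: NBS (1.0 equiv), CH2Cl2, −78 °C to 0 °C, dark
Reagents that add atoms: N-bromosuccinimide, O=C1CCC(=O)N1Br
Why: Electrophilic aromatic bromination; C6 is ortho to the hydroxyl, para to a dioxole oxygen and unhindered, whereas C4 lies between two oxygen substituents, and one equivalent of NBS at low temperature limits dibromination and oxidation to the quinone.

Step 3
Reactants: 5 6-bromo-1,3-benzodioxol-5-ol
Product: 8 6-(trimethylsilyl)-1,3-benzodioxol-5-yl trifluoromethanesulfonate, via aryl silyl ether 6 (not isolated), via lithium silylphenoxide 7 (not isolated)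
Conditions: HMDS (0.6 equiv), THF, 65 °C, then evaporation; n-BuLi (1.1 equiv), THF, −100 °C to −78 °C; then Tf2O (1.2 equiv), −100 °C to rt
Reagents that add atoms: hexamethyldisilazane, C[Si](C)(C)N[Si](C)(C)C; trifluoromethanesulfonic anhydride, O=S(=O)(OS(=O)(=O)C(F)(F)F)C(F)(F)F
Why: O-silylation gives 6; bromine–lithium exchange then sets off a 1,3 O-to-C silyl shift (retro-Brook rearrangement) driven by formation of the phenoxide 7, which Tf2O traps on oxygen; the position of bromine in 5 fixes the ortho relationship of silyl group and triflate.

Step 4
Reactants: 8 6-(trimethylsilyl)-1,3-benzodioxol-5-yl trifluoromethanesulfonate; 3 methyl (Z)-3-hydroxy-2-(3,4,5-trimethoxyphenyl)prop-2-enoate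
Product: 11 6,7-methylenedioxy-3-(3,4,5-trimethoxyphenyl)chromen-4-one, via aryne 9 (not isolated), via aryl anion 10 (not isolated)
Conditions: 3 (1.0 equiv), 8 (1.3 equiv), CsF (4 equiv), THF, 65 °C, 24 h
Reagents that add atoms: none
Why: Proposed new method: fluoride attacks the silicon of 8 and triflate leaves to give aryne 9, while CsF turns 3 into its cesium enolate. The enolate oxygen adds to 9 (O1–C8a), and the aryl anion 10 so formed, ortho to the new vinyl ether oxygen, attacks the ester carbonyl held cis to it across C2=C3 (C4–C4a) and expels methoxide. The closest known reaction type is the fluoride-induced annulation of arynes with salicylate esters to xanthones, which runs through the same O-arylation and intramolecular acyl substitution; the enolate oxygen of a 2-formyl ester in place of a phenoxide is the untested element. Ring C closes by a 6-exo-trig attack on the ester, and no stereocentre is formed. Regiochemistry needs no control because 9 is symmetric, so either aryne carbon gives the same product. The step needs O- over C-arylation (C-attack would open the known aryne insertion into the C–CHO bond of a 1,3-dicarbonyl compound), which the fully substituted, aryl-shielded α-carbon and the exposed, charge-bearing formyl oxygen should secure. It also needs ring closure to outrun protonation of 10, which THF (no acidic C–H) and the chelated U-shaped cesium enolate, leading to the Z vinyl ether, should secure. Sparingly soluble CsF releases 9 slowly, which keeps 10 from adding to a second aryne.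

Step 5
Reactants: 11 6,7-methylenedioxy-3-(3,4,5-trimethoxyphenyl)chromen-4-one
Product: 12 6,7-dihydroxy-3-(3,4,5-trimethoxyphenyl)chromen-4-one
Conditions: BCl3 (3 equiv, 1 M in CH2Cl2), CH2Cl2, −78 °C to −10 °C; then H2O, THF, rt
Reagents that add atoms: none
Why: Lewis acid cleavage of an aryl methylenedioxy acetal: BCl3 binds a dioxole oxygen, chloride opens the O–CH2–O bridge, and aqueous work-up frees both hydroxyls and releases the methylene carbon as formaldehyde; at low temperature BCl3 is known to cleave this acetal in preference to aryl methyl ethers that have no chelating carbonyl next to them, and 11 has no methoxy group on C5.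

Step 6
Reactants: 12 6,7-dihydroxy-3-(3,4,5-trimethoxyphenyl)chromen-4-one
Product: 13 7-benzyloxy-6-hydroxy-3-(3,4,5-trimethoxyphenyl)chromen-4-one
Conditions: BnBr (1.1 equiv), NaHCO3 (1.5 equiv), NaI (0.1 equiv), DMF, 40 °C
Reagents that add atoms: benzyl bromide, BrCc1ccccc1
Why: Williamson ether synthesis under acidity control: the 7-hydroxyl is para to C4a and conjugated with the C4 carbonyl (a vinylogous carboxylic acid), so NaHCO3 should ionise it and leave the 6-hydroxyl protonated, and only the 7-phenoxide is benzylated.

Step 7
Reactants: 13 7-benzyloxy-6-hydroxy-3-(3,4,5-trimethoxyphenyl)chromen-4-one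
Product: 14 7-benzyloxy-6-methoxy-3-(3,4,5-trimethoxyphenyl)chromen-4-one
Conditions: MeI (2 equiv), K2CO3 (2 equiv), acetone, 56 °C
Reagents that add atoms: iodomethane, CI
Why: Williamson methylation of the only remaining hydroxyl; K2CO3 in acetone is not nucleophilic enough to open the pyranone at C2.

Step 8
Reactants: 14 7-benzyloxy-6-methoxy-3-(3,4,5-trimethoxyphenyl)chromen-4-one
Product: 15 7-hydroxy-6-methoxy-3-(3,4,5-trimethoxyphenyl)chromen-4-one (CNP0251581.0)
Conditions: H2 (1 atm), 10% Pd/C, EtOAc/MeOH, rt
Reagents that add atoms: none
Why: Hydrogenolysis of a benzyl aryl ether; at 1 atm O-debenzylation is much faster than reduction of the conjugated C2=C3 bond, and the aryl methyl ethers are inert.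

## Compound list

1 | methyl 2-(3,4,5-trimethoxyphenyl)acetate | COC(=O)Cc1cc(OC)c(OC)c(OC)c1 | starting material
2 | methyl formate | COC=O | starting material
3 | methyl (Z)-3-hydroxy-2-(3,4,5-trimethoxyphenyl)prop-2-enoate | COC(=O)/C(=C\O)c1cc(OC)c(OC)c(OC)c1 | intermediate
4 | sesamol (1,3-benzodioxol-5-ol) | Oc1ccc2OCOc2c1 | starting material
5 | 6-bromo-1,3-benzodioxol-5-ol | Oc1cc2OCOc2cc1Br | intermediate
6 | [(6-bromo-1,3-benzodioxol-5-yl)oxy]trimethylsilane (formed in the flask) | C[Si](C)(C)Oc1cc2OCOc2cc1Br | intermediate
7 | lithium 6-(trimethylsilyl)-1,3-benzodioxol-5-olate (formed in the flask) | [Li+].[O-]c1cc2OCOc2cc1[Si](C)(C)C | intermediate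
8 | 6-(trimethylsilyl)-1,3-benzodioxol-5-yl trifluoromethanesulfonate | C[Si](C)(C)c1cc2OCOc2cc1OS(=O)(=O)C(F)(F)F | intermediate
9 | 5,6-didehydro-1,3-benzodioxole (4,5-methylenedioxybenzyne; formed in the flask) | C1OC2=CC#CC=C2O1 | intermediate
10 | cesium 6-{[(Z)-3-methoxy-3-oxo-2-(3,4,5-trimethoxyphenyl)prop-1-en-1-yl]oxy}-1,3-benzodioxol-5-ide (formed in the flask) | [Cs+].COC(=O)/C(=C\Oc1cc2OCOc2c[c-]1)c1cc(OC)c(OC)c(OC)c1 | intermediate
11 | 6,7-methylenedioxy-3-(3,4,5-trimethoxyphenyl)chromen-4-one | COc1cc(-c2coc3cc4OCOc4cc3c2=O)cc(OC)c1OC | intermediate
12 | 6,7-dihydroxy-3-(3,4,5-trimethoxyphenyl)chromen-4-one | COc1cc(-c2coc3cc(O)c(O)cc3c2=O)cc(OC)c1OC | intermediate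
13 | 7-benzyloxy-6-hydroxy-3-(3,4,5-trimethoxyphenyl)chromen-4-one | COc1cc(-c2coc3cc(OCc4ccccc4)c(O)cc3c2=O)cc(OC)c1OC | intermediate
14 | 7-benzyloxy-6-methoxy-3-(3,4,5-trimethoxyphenyl)chromen-4-one | COc1cc2c(=O)c(-c3cc(OC)c(OC)c(OC)c3)coc2cc1OCc1ccccc1 | intermediate
15 | 7-hydroxy-6-methoxy-3-(3,4,5-trimethoxyphenyl)chromen-4-one (CNP0251581.0) | COc1cc2c(=O)c(-c3cc(OC)c(OC)c(OC)c3)coc2cc1O | target

## Step count and risks

Total step count: 8. Longest linear sequence: 7 steps (steps 2 to 8, from 4 to 15); step 1 is a one-step branch that joins at step 4.

The least certain steps are step 4 (the key step), then steps 5, 6 and 3.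

**Step 4 (key step).** The enolate may be arylated on carbon and then fragment, which amounts to insertion of the aryne into the C–CHO bond. The aryl anion may be protonated before it reaches the ester, or the enolate may react in its extended geometry, which cannot close. Each of these processes would consume both partners without forming ring C.

The fallback uses the classical deoxybenzoin route and sets out from 1 and 4.
- 1 is saponified (LiOH, THF/H2O) to 2-(3,4,5-trimethoxyphenyl)acetic acid F1.
- F1 acylates 4 ortho to the hydroxyl in BF3·OEt2 at 80 °C (Friedel–Crafts acylation at the same carbon that step 2 brominates) to give 1-(6-hydroxy-1,3-benzodioxol-5-yl)-2-(3,4,5-trimethoxyphenyl)ethanone F2.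
- Condensation of the activated methylene of F2 with N,N-dimethylformamide dimethyl acetal in toluene at 90 °C gives (E)-3-(dimethylamino)-1-(6-hydroxy-1,3-benzodioxol-5-yl)-2-(3,4,5-trimethoxyphenyl)prop-2-en-1-one F3.
- F3 should close on warming in acetic acid by conjugate addition of the phenol and loss of the amine, and the route is rejoined at 11.

This fallback forms C4–C4a by electrophilic substitution and therefore depends on the activated ring A, which the key step does not need.

**Step 5.** The dioxole opening is slowed by complexation of BCl3 at the C4 carbonyl. Chemoselectivity may then be lost through cleavage of the central 4'-methyl ether, and the transient chloromethyl ether may alkylate the electron-rich ring B.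

The fallback is oxidative and sets out from 11. Pb(OAc)4 in benzene at 80 °C acetoxylates the acetal C–H bond to give racemic 8-oxo-7-(3,4,5-trimethoxyphenyl)-8H-[1,3]dioxolo[4,5-g]chromen-2-yl acetate F4. This orthoester is hydrolysed by aqueous acetic acid in THF through the monoformate, and the route is rejoined at 12. No Lewis acid touches the methyl ethers.

**Step 6.** Discrimination between the two hydroxyls may be incomplete because the proton moves within the hydrogen-bonded catechol monoanion, leading to alkylation at O6 and to double benzylation.

The fallback reverses the selectivity principle and sets out from 12. NaH (2.2 equiv) in DMSO forms the dianion, and one equivalent of MeI is added. In the dianion the 6-phenoxide is not conjugated with the carbonyl and is the more nucleophilic one, as in the known dianion alkylation of catechols that carry a para acceptor. Methylation at O6 followed by acidification should lead directly to 15, where the route is rejoined; steps 7 and 8 are left out. This fallback makes no new compound (F0).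

**Step 3.** The aryllithium may be protonated before the silyl shift, the acetal CH2 may be deprotonated in competition, or the migration may be incomplete, so that a triflate without the silyl group is carried on.

The fallback separates C-silylation from triflation and sets out from 5. n-BuLi (2.2 equiv) in THF at −78 °C followed by Me3SiCl (2.5 equiv) gives trimethyl{[6-(trimethylsilyl)-1,3-benzodioxol-5-yl]oxy}silane F5 by direct silylation of the O,C-dilithio species. K2CO3 in MeOH cleaves only the O–Si bond to give 6-(trimethylsilyl)-1,3-benzodioxol-5-ol F6, which can be purified and checked. Tf2O and pyridine in CH2Cl2 at 0 °C then give the triflate, and the route is rejoined at 8.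

## Further compounds

F1 | step 4 | 2-(3,4,5-trimethoxyphenyl)acetic acid | COc1cc(CC(O)=O)cc(OC)c1OC
F2 | step 4 | 1-(6-hydroxy-1,3-benzodioxol-5-yl)-2-(3,4,5-trimethoxyphenyl)ethanone | COc1cc(CC(=O)c2cc3OCOc3cc2O)cc(OC)c1OC
F3 | step 4 | (E)-3-(dimethylamino)-1-(6-hydroxy-1,3-benzodioxol-5-yl)-2-(3,4,5-trimethoxyphenyl)prop-2-en-1-one | COc1cc(/C(=C\N(C)C)C(=O)c2cc3OCOc3cc2O)cc(OC)c1OC
F4 | step 5 | 8-oxo-7-(3,4,5-trimethoxyphenyl)-8H-[1,3]dioxolo[4,5-g]chromen-2-yl acetate (racemic, one enantiomer drawn) | COc1cc(-c2coc3cc4O[C@@H](OC(C)=O)Oc4cc3c2=O)cc(OC)c1OC
F0 | step 6 | none | none
F5 | step 3 | trimethyl{[6-(trimethylsilyl)-1,3-benzodioxol-5-yl]oxy}silane | C[Si](C)(C)Oc1cc2OCOc2cc1[Si](C)(C)C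
F6 | step 3 | 6-(trimethylsilyl)-1,3-benzodioxol-5-ol | Oc1cc2OCOc2cc1[Si](C)(C)C
A1 | alternative 1 | pentacarbonyl[(1-tert-butoxyvinyl)(methoxy)carbene]chromium, (CO)5Cr=C(OMe)C(OtBu)=CH2 | COC(C(=C)OC(C)(C)C)=[Cr](=C=O)(=C=O)(=C=O)(=C=O)=C=O
A2 | alternative 1 | 3-(tert-butyldimethylsilyloxy)-4-(3,4,5-trimethoxyphenyl)but-1-yne (racemic, one enantiomer drawn) | C#C[C@@H](O[Si](C)(C)C(C)(C)C)Cc1cc(OC)c(OC)c(OC)c1
A3 | alternative 1 | 5-tert-butoxy-2-[1-(tert-butyldimethylsilyloxy)-2-(3,4,5-trimethoxyphenyl)ethyl]-4-methoxyphenol (racemic, one enantiomer drawn) | COc1cc([C@@H](O[Si](C)(C)C(C)(C)C)Cc2cc(OC)c(OC)c(OC)c2)c(O)cc1OC(C)(C)C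
A4 | alternative 1 | 1-(4-tert-butoxy-2-hydroxy-5-methoxyphenyl)-2-(3,4,5-trimethoxyphenyl)ethanone | COc1cc(C(=O)Cc2cc(OC)c(OC)c(OC)c2)c(O)cc1OC(C)(C)C
A5 | alternative 2 | (E)-1-(4-benzyloxy-2-hydroxy-5-methoxyphenyl)-3-(dimethylamino)prop-2-en-1-one | COc1cc(C(=O)/C=C/N(C)C)c(O)cc1OCc1ccccc1
A6 | alternative 2 | 2,6-dimethoxyphenol | COc1cccc(OC)c1O
A7 | alternative 2 | 7-benzyloxy-3-(4-hydroxy-3,5-dimethoxyphenyl)-6-methoxychromen-4-one | COc1cc2c(=O)c(-c3cc(OC)c(O)c(OC)c3)coc2cc1OCc1ccccc1
A8 | alternative 3 | (Z)-3-[3-(benzyloxy)-4-methoxyphenoxy]-2-(3,4,5-trimethoxyphenyl)acrylic acid | COc1ccc(O/C=C(\C(O)=O)c2cc(OC)c(OC)c(OC)c2)cc1OCc1ccccc1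
A9 | alternative 3 | 7-benzyloxy-6-methoxy-3-(3,4,5-trimethoxyphenyl)chromen-4-one | COc1cc2c(=O)c(-c3cc(OC)c(OC)c(OC)c3)coc2cc1OCc1ccccc1
A10 | alternative 3 | 3-(benzyloxy)-4-methoxyphenol | COc1ccc(O)cc1OCc1ccccc1
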